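Atom numbers used throughout: ring A = C1–C5 and C10 (gem-dimethyl on C4); ring B = C5–C10 (methyl on C8, chain on C9); chain C11–C16 with the hydroxymethyl group on C13; butenolide carbons C17–C20 (C17 bonded to C16, C19 the lactone carbonyl).

## The problem

The target 26 is a C25 terpenoid. Its core is a cis-fused octahydronaphthalene (rings A and B) with a tetrasubstituted C8=C9 alkene. C9 carries a chain that ends, through a conjugated diene, in a 4-substituted furan-2(5H)-one.

There are only two stereocentres, and they are adjacent: the C5 methine and the quaternary C10, whose methyl group is cis to H5. C5 can be set by a reliable asymmetric reaction and can then control C10; the reverse order has no practical solution. The cis ring fusion is the opposite of what a cationic polyene cyclisation gives, so ring closure has to be forced onto one face of a preformed ring. C10 is also crowded, lying between C5 (next to the C4 gem-dimethyl group) and the tetrasubstituted alkene.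

In the chain, two geometries must be fixed by the bond-forming steps themselves: the trisubstituted C13=C14 alkene (C12 cis to C15, CH2OH cis to H14) and the E C15=C16 alkene.

Several groups will not survive rough treatment. The butenolide has an electrophilic carbonyl and acidic C20 protons and is incompatible with Grignard reagents, hydrides and strong base. The triene–lactone chromophore is sensitive to light and acid. The allylic primary alcohol and the acid-labile, electron-rich C8=C9 alkene must also be spared, the latter in any reduction.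

The feature that opens the route is the position of C10 between C9 and C5. C9 is an alkene carbon in the target and can therefore carry palladium. C5 can anchor the C6–C7–C8 tether. An alkenylpalladium at C9, tethered through C5, can reach a C10=C1 alkene of ring A only on the face that bears C6. One insertion therefore gives ring B, the quaternary centre and the cis fusion.

## Retrosynthesis

**C16–C17 (26 ⇒ 23 + 25).** The butenolide is detached as stannane 25 from dienyl iodide 23, to be joined by a Stille coupling. The neighbouring cuts, olefinations at C15=C16 or C13=C14 with a butenolide-bearing partner, would expose the lactone to base and leave alkene geometry to selectivity. The sp2–sp2 coupling is stereospecific and neutral. This places the most fragile part of the molecule in the last step; the forward reaction must tolerate a free allylic alcohol. Stannane 25 is one step from bromobutenolide 24.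

**C16–I (23 ⇒ 22).** The iodide is traced to the trimethylsilyl group of dienylsilane 22. Silicon is the one C16 substituent that survives a Grignard reagent and can still be exchanged for iodine with retention. The forward iododesilylation must act at C16 and leave the C8=C9 alkene alone.

**C12–C13 and C14–H (22 ⇒ 16 + 19).** Cutting C12–C13 divides the molecule into bicyclic bromide 16 and the five-carbon enynol 19. An anti-carbomagnesiation of the propargylic alcohol, directed by its alkoxide, puts C12 on C13 and hydrogen on C14 with C12 cis to C15. An olefination at C13=C14 would give the same alkene with only moderate geometric control. Enynol 19 is cut at C14–C15 into alkenyl bromide 17 and propargyl alcohol 18 (Sonogashira coupling), so the E geometry of C15=C16 is bought.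

**Adjustments at C12 and C1–C2 (16 ⇒ 15 ⇒ 14 ⇒ 13).** Bromide 16 comes from alcohol 15, this from silyl ether 14, and 14 from diene 13 by saturation of the ring-A alkene. The reduction has to distinguish a disubstituted from a tetrasubstituted alkene; diimide does this by its steep dependence on substitution.

**C9–C10 (13 ⇒ 12), the key cut.** Opening ring B at C9–C10 gives alkenyl iodide 12, in which ring A keeps a C10=C1 alkene and C5 carries the whole tether. Cutting C5–C10 or C5–C6 instead would leave the quaternary centre to be made without a stereochemical anchor. Cutting C9–C10 lets C5 dictate C10 and brings in the tetrasubstituted alkene with C11 and C12 attached. The forward Heck reaction must insert at a fully substituted alkene carbon in the 6-exo mode. It requires C7 cis to iodine in 12.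

**C7–C8 and C9–I (12 ⇒ 11 ⇒ 7 + 8).** The tetrasubstituted alkenyl iodide is taken apart at C7–C8. A syn-carbomagnesiation of pent-3-yn-1-ol 8 by the Grignard reagent of bromide 7, followed by iodination, gives 11 with C7 cis to iodine. The alternative cut with a methyl Grignard reagent on a longer alkynol would give the wrong geometry, because the added group and the metal end cis. Silylation of 11 gives 12.

**C5–C6 (7 ⇒ 6 ⇒ 5 ⇒ 2 + 3 ⇒ 1).** Bromide 7 comes from alcohol 6 and ester 5. The C5–C6 bond of 5 is formed by a Johnson–Claisen rearrangement of allylic alcohol 2 with orthoester 3, which transfers the carbinol configuration to C5 and moves the alkene to C10=C1, where the Heck step needs it. Alcohol 2 is the reduction product of the purchasable enone 1. Compared with alkylating a ring-A enolate, the sigmatropic route sets C5 next to a quaternary carbon without competing regiochemistry.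

## Roads not taken

**Alternative 1:** The cut is C16–C17 together with the lactone O–C19 bond, so the butenolide is built on the chain instead of being brought in. In the forward step Pd(OAc)2 with tris(2,6-dimethoxyphenyl)phosphine adds the terminal alkyne C–H of the bicyclic enyne A2 across ethyl 4-hydroxybut-2-ynoate A3. The cis hydroxy ester so formed lactonises to the 4-alkynylbutenolide A1.
- Merits: the step is atom-economical and needs no tin. It saves the separate stannane (step 14) and avoids an electrophilic iodination near the C8=C9 alkene. A2 would come from bromide 16 by a carbomagnesiation like step 12.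
- Weak point: A1 has an alkyne at C15–C16 where the target has an E alkene. A trans-selective semireduction is needed on an alkyne that lies between a trisubstituted alkene and a butenolide. Dissolving-metal and hydride methods attack the lactone. A trans-hydrometalation followed by protodemetalation adds two steps of uncertain regiochemistry before the final desilylation.
- Comparison: this road is better in atom economy, in avoiding tin and by one fragment step. The chosen plan sets against it that the C15=C16 geometry is bought with 17 and carried stereospecifically, and that the last step is neutral and at room temperature. The alternative does not touch the core; it needs the same bromide 16.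

**Alternative 2:** The cut is C5–C10 and C6–C7 at once. An intramolecular Diels–Alder reaction of the acyclic trienal A5 is catalysed by a chiral 5-benzyl-2-tert-butyl-3-methylimidazolidin-4-one salt. The iminium ion of the E enal (C5=C6) adds to the C7=C8–C9=C10 diene. Because the tether occupies the Z position at C10, the product A4 is cis-fused.
- Merits: both rings, two C–C bonds and both ring stereocentres arise in one catalytic enantioselective step. On ring construction alone this is shorter than the chosen sequence of reduction, Claisen rearrangement and Heck closure.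
- Weak points: the diene terminus C10 is fully substituted with the tether inside, so the reactive s-cis conformer is strained and 1,5-hydrogen shift competes. The dienophile carbon C5 is neopentylic (next to C4), where iminium activation is least effective. A4 carries a formyl group on C6 that the target lacks and that must be excised in one to three further steps. A5 itself needs a stereodefined tetrasubstituted C9=C10 alkene, the same geometric problem that the chosen route solves in 11.
- Comparison: the chosen plan sets against the shorter ring construction that each stereo-determining step is a known reaction class on a closely related substrate, and that no carbon has to be removed.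

**Alternative 3:** The cut is C5–C10, made by an Ireland–Claisen ring contraction. The silyl ketene acetal of the 6-alkenyl δ-lactone A7 rearranges through a bridged, boat-like transition state. The lactone C–O bond at C2 breaks and C5–C10 forms, giving the ring-A acid A6 with the carboxyl group cis to the C9 substituent.
- Merits: a sigmatropic shift tolerates congestion at C10 better than a migratory insertion. The C5/C10 relation follows from the alkene geometry and the absolute configuration from the lactone carbinol. On the single question of how to make C10 quaternary this road is the more secure one.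
- Weak points: A6 has no ring B. C7 and the C8 methyl group are absent. C6 is a carboxyl group on a carbon flanked by two quaternary centres, so chain extension there is hard. The exocyclic methylene on C9 must become the tetrasubstituted C8=C9 alkene by a ring closure of the most demanding kind. A7 needs a stereodefined trisubstituted diene and an enantioenriched carbinol before the key step.
- Comparison: the chosen plan sets against the safer quaternary centre that its key step also delivers ring B and the tetrasubstituted alkene with C11 and C12 in place, and that its chirality comes from a catalytic reduction of a purchasable enone.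

Key step: step 7

Remark on the chemistry: (E)-(2-bromoethenyl)trimethylsilane 17 and 4-bromofuran-2(5H)-one 24 are taken to be purchasable. The alkoxides of 8 and 19 are pre-formed with EtMgBr so that the Grignard reagents 9 and 20 are not spent on the hydroxyl proton.

## Steps

Step 1
Reactants: 1 2,4,4-trimethylcyclohex-2-en-1-one
Product: 2 (1S)-2,4,4-trimethylcyclohex-2-en-1-ol
Conditions: (R)-1-methyl-3,3-diphenyltetrahydro-1H,3H-pyrrolo[1,2-c][1,3,2]oxazaborole (10 mol%), BH3·SMe2, THF, −20 °C; MeOH
Reagents that add atoms: none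
Why: Corey–Bakshi–Shibata reduction; the catalyst binds the carbonyl with the α-methyl alkenyl arm as the large group and the ring CH2 as the small one, so the (R)-catalyst should deliver hydride to the face that gives the (S)-carbinol. 1,2-Reduction is favoured because the β-carbon is shielded by the C4 gem-dimethyl group.

Step 2
Reactants: 2 (1S)-2,4,4-trimethylcyclohex-2-en-1-ol; 3 triethyl orthoacetate
Product: 5 ethyl 2-[(1R)-2,6,6-trimethylcyclohex-2-en-1-yl]acetate, via mixed ketene acetal 4 (not isolated)
Conditions: MeC(OEt)3 (5 equiv), EtCO2H (cat.), 140 °C, EtOH distilled off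
Reagents that add atoms: none
Why: Johnson–Claisen rearrangement; the suprafacial [3,3] shift delivers CH2CO2Et to the alkene carbon next to C4 on the ring face from which the C–O bond departs, so the carbinol configuration of 2 becomes the (R) configuration at C5. The ring alkene ends at C10=C1 with its methyl on C10.

Step 3
Reactants: 5 ethyl 2-[(1R)-2,6,6-trimethylcyclohex-2-en-1-yl]acetate
Product: 6 2-[(1R)-2,6,6-trimethylcyclohex-2-en-1-yl]ethan-1-ol
Conditions: LiAlH4, Et2O, 0 °C
Reagents that add atoms: none
Why: Hydride reduction of an ester to the primary alcohol (C7); the isolated trisubstituted alkene and C5 are not touched.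

Step 4
Reactants: 6 2-[(1R)-2,6,6-trimethylcyclohex-2-en-1-yl]ethan-1-ol
Product: 7 (6R)-6-(2-bromoethyl)-1,5,5-trimethylcyclohex-1-ene
Conditions: CBr4, PPh3, CH2Cl2, 0 °C
Reagents that add atoms: tetrabromomethane, BrC(Br)(Br)Br
Why: Appel bromination of a primary alcohol by SN2 displacement of the oxyphosphonium ion under neutral conditions, which spares the acid-sensitive ring alkene.

Step 5
Reactants: 7 (6R)-6-(2-bromoethyl)-1,5,5-trimethylcyclohex-1-ene; 8 pent-3-yn-1-ol
Product: 11 (3Z)-3-iodo-4-methyl-6-[(1R)-2,6,6-trimethylcyclohex-2-en-1-yl]hex-3-en-1-ol, via Grignard reagent 9 (not isolated), via alkenylmagnesium alkoxide 10 (not isolated)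
Conditions: 7, Mg, THF, 40 °C (1.5 equiv of 9); 8, EtMgBr (0.95 equiv), THF, 0 °C; combine, Fe(acac)3 (10 mol%), THF, −40 → 0 °C; I2, −78 → 0 °C; aq. Na2S2O3
Reagents that add atoms: iodine, II
Why: Iron-catalysed, alkoxide-directed syn-carbomagnesiation of a homopropargylic alcohol; the alkyl group adds to the alkyne carbon remote from oxygen (C8) and magnesium to C9, where it closes a five-membered chelate with the alkoxide. Iodinolysis with retention then places iodine cis to C7, the geometry the Heck step needs.

Step 6
Reactants: 11 (3Z)-3-iodo-4-methyl-6-[(1R)-2,6,6-trimethylcyclohex-2-en-1-yl]hex-3-en-1-ol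
Product: 12 tert-butyl{[(3Z)-3-iodo-4-methyl-6-[(1R)-2,6,6-trimethylcyclohex-2-en-1-yl]hex-3-en-1-yl]oxy}dimethylsilane
Conditions: TBSCl, imidazole, DMF, rt
Reagents that add atoms: tert-butyl(chloro)dimethylsilane, CC(C)(C)[Si](C)(C)Cl
Why: Standard silylation of a primary alcohol; the hydroxyl is masked because a palladium alkoxide chelated to C9 could divert the alkenylpalladium of step 7 by β-hydride elimination and reduce the C–I bond.

Step 7
Reactants: 12 tert-butyl{[(3Z)-3-iodo-4-methyl-6-[(1R)-2,6,6-trimethylcyclohex-2-en-1-yl]hex-3-en-1-yl]oxy}dimethylsilane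
Product: 13 tert-butyl(dimethyl){2-[(4aR,8aS)-2,5,5,8a-tetramethyl-3,4,4a,5,6,8a-hexahydronaphthalen-1-yl]ethoxy}silane
Conditions: Pd(OAc)2 (10 mol%), PPh3 (30 mol%), Ag2CO3, MeCN, 80 °C
Reagents that add atoms: none
Why: Intramolecular Heck reaction: zerovalent palladium, formed from Pd(OAc)2 and PPh3, inserts into the C9–I bond, Ag2CO3 removes iodide, and the cationic alkenylpalladium adds syn across the C10=C1 alkene to form C9–C10. The closest known reaction type is the Heck cyclisation of alkenyl halides onto trisubstituted cycloalkenes, which gives cis-fused bicycles with a quaternary carbon. Ring B closes in the 6-exo-trig mode. The new stereocentre C10 is controlled by C5: the three-atom tether from C5 lets the C9–Pd bond reach C10 only on the ring-A face that carries C6, so C9–C10 and C5–C6 end cis and the C10 methyl is pushed to the face of H5. Palladium on C1 has no hydrogen on C10 and finds a syn hydrogen only at C2, so β-hydride elimination gives the C1=C2 alkene; a later shift of this alkene to C2=C3 would be harmless because step 8 saturates either. The step needs 6-exo over 7-endo regioselectivity, which the tether length and the smaller ring secure. It also needs C7 cis to the metal, which the syn addition of step 5 provides. The tetrasubstituted C8=C9 alkene is carried in unchanged, with C11 and C12 attached.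

Step 8
Reactants: 13 tert-butyl(dimethyl){2-[(4aR,8aS)-2,5,5,8a-tetramethyl-3,4,4a,5,6,8a-hexahydronaphthalen-1-yl]ethoxy}silane
Product: 14 tert-butyl(dimethyl){2-[(4aR,8aS)-2,5,5,8a-tetramethyl-3,4,4a,5,6,7,8,8a-octahydronaphthalen-1-yl]ethoxy}silane
Conditions: TsNHNH2 (excess, in portions), NaOAc, DME–H2O, reflux
Reagents that add atoms: none
Why: Diimide reduction; the concerted syn transfer of H2 slows steeply with alkene substitution, so the cis-disubstituted ring-A alkene should be saturated while the tetrasubstituted C8=C9 alkene stays. No stereocentre is formed.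

Step 9
Reactants: 14 tert-butyl(dimethyl){2-[(4aR,8aS)-2,5,5,8a-tetramethyl-3,4,4a,5,6,7,8,8a-octahydronaphthalen-1-yl]ethoxy}silane
Product: 15 2-[(4aR,8aS)-2,5,5,8a-tetramethyl-3,4,4a,5,6,7,8,8a-octahydronaphthalen-1-yl]ethan-1-ol
Conditions: Bu4NF, THF, rt
Reagents that add atoms: none
Why: Fluoride cleavage of the Si–O bond; nothing else in the molecule responds to fluoride.

Step 10
Reactants: 15 2-[(4aR,8aS)-2,5,5,8a-tetramethyl-3,4,4a,5,6,7,8,8a-octahydronaphthalen-1-yl]ethan-1-ol
Product: 16 (4aR,8aS)-1-(2-bromoethyl)-2,5,5,8a-tetramethyl-3,4,4a,5,6,7,8,8a-octahydronaphthalene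
Conditions: CBr4, PPh3, CH2Cl2, 0 °C
Reagents that add atoms: tetrabromomethane, BrC(Br)(Br)Br
Why: Appel bromination; the SN2 pathway under neutral conditions avoids ionisation of the homoallylic position and acid-induced migration of the C8=C9 alkene.

Step 11
Reactants: 17 (E)-(2-bromoethenyl)trimethylsilane; 18 prop-2-yn-1-ol
Product: 19 (4E)-5-(trimethylsilyl)pent-4-en-2-yn-1-ol
Conditions: PdCl2(PPh3)2 (3 mol%), CuI (5 mol%), i-Pr2NH, THF, rt → 40 °C
Reagents that add atoms: none
Why: Sonogashira coupling of an alkenyl bromide with a terminal alkyne; oxidative addition and reductive elimination proceed with retention, so the E geometry of 17 becomes that of C15=C16. The C–Si bond is inert.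

Step 12
Reactants: 16 (4aR,8aS)-1-(2-bromoethyl)-2,5,5,8a-tetramethyl-3,4,4a,5,6,7,8,8a-octahydronaphthalene; 19 (4E)-5-(trimethylsilyl)pent-4-en-2-yn-1-ol
Product: 22 (2E,4E)-2-{2-[(4aR,8aS)-2,5,5,8a-tetramethyl-3,4,4a,5,6,7,8,8a-octahydronaphthalen-1-yl]ethyl}-5-(trimethylsilyl)penta-2,4-dien-1-ol, via Grignard reagent 20 (not isolated), via dienylmagnesium alkoxide 21 (not isolated)
Conditions: 16, Mg, Et2O, reflux; 19 (1.5 equiv), EtMgBr (0.95 equiv per 19), Et2O, 0 °C; combine, CuI (10 mol%), −10 °C → rt; aq. NH4Cl
Reagents that add atoms: none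
Why: Copper-catalysed, alkoxide-directed anti-carbomagnesiation of a propargylic alcohol; the alkyl group adds to the alkyne carbon next to the carbinol (C13) and magnesium to C14 on the opposite side, held in a five-membered chelate with the alkoxide. Protonation with retention then leaves C12 cis to C15 and CH2OH cis to H14.

Step 13
Reactants: 22 (2E,4E)-2-{2-[(4aR,8aS)-2,5,5,8a-tetramethyl-3,4,4a,5,6,7,8,8a-octahydronaphthalen-1-yl]ethyl}-5-(trimethylsilyl)penta-2,4-dien-1-ol
Product: 23 (2E,4E)-5-iodo-2-{2-[(4aR,8aS)-2,5,5,8a-tetramethyl-3,4,4a,5,6,7,8,8a-octahydronaphthalen-1-yl]ethyl}penta-2,4-dien-1-ol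
Conditions: NIS (1.1 equiv), MeCN, 0 °C, dark
Reagents that add atoms: N-iodosuccinimide, O=C1CCC(=O)N1I
Why: Iododesilylation of an alkenylsilane; iodine attacks C16 ipso to silicon because the resulting cation at C15 is both β to silicon and allylic, and loss of the silyl group restores the alkene with retention of the E geometry.

Step 14
Reactants: 24 4-bromofuran-2(5H)-one
Product: 25 4-(tributylstannyl)furan-2(5H)-one
Conditions: (Bu3Sn)2, Pd(PPh3)4 (5 mol%), toluene, 100 °C
Reagents that add atoms: hexabutyldistannane, CCCC[Sn](CCCC)(CCCC)[Sn](CCCC)(CCCC)CCCC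
Why: Palladium-catalysed stannylation of an alkenyl bromide with a distannane (oxidative addition, Sn–Sn transmetalation, reductive elimination); the β-bromo enoate is an activated substrate.

Step 15
Reactants: 23 (2E,4E)-5-iodo-2-{2-[(4aR,8aS)-2,5,5,8a-tetramethyl-3,4,4a,5,6,7,8,8a-octahydronaphthalen-1-yl]ethyl}penta-2,4-dien-1-ol; 25 4-(tributylstannyl)furan-2(5H)-one
Product: 26 4-[(1E,3E)-4-(hydroxymethyl)-6-[(4aR,8aS)-2,5,5,8a-tetramethyl-3,4,4a,5,6,7,8,8a-octahydronaphthalen-1-yl]hexa-1,3-dien-1-yl]furan-2(5H)-one
Conditions: Pd2(dba)3 (5 mol%), AsPh3 (20 mol%), CuI (10 mol%), NMP, rt, dark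
Reagents that add atoms: none
Why: Stille coupling of an alkenyl iodide with an alkenylstannane, stereospecific at both partners, so C15=C16 stays E. The neutral room-temperature conditions tolerate the free allylic alcohol and the base-sensitive butenolide.

## Compound list

1 | 2,4,4-trimethylcyclohex-2-en-1-one | CC1=CC(C)(C)CCC1=O | starting material
2 | (1S)-2,4,4-trimethylcyclohex-2-en-1-ol | CC1=CC(C)(C)CC[C@@H]1O | intermediate
3 | triethyl orthoacetate | CCOC(C)(OCC)OCC | starting material
4 | 1-ethoxy-1-{[(1S)-2,4,4-trimethylcyclohex-2-en-1-yl]oxy}ethene (mixed ketene acetal) | C=C(OCC)O[C@H]1CCC(C)(C)C=C1C | intermediate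
5 | ethyl 2-[(1R)-2,6,6-trimethylcyclohex-2-en-1-yl]acetate | CC1=CCCC(C)(C)[C@H]1CC(=O)OCC | intermediate
6 | 2-[(1R)-2,6,6-trimethylcyclohex-2-en-1-yl]ethan-1-ol | CC1=CCCC(C)(C)[C@H]1CCO | intermediate
7 | (6R)-6-(2-bromoethyl)-1,5,5-trimethylcyclohex-1-ene | CC1=CCCC(C)(C)[C@H]1CCBr | intermediate
8 | pent-3-yn-1-ol | CC#CCCO | starting material
9 | {2-[(1R)-2,6,6-trimethylcyclohex-2-en-1-yl]ethyl}magnesium bromide | CC1=CCCC(C)(C)[C@H]1CC[Mg]Br | intermediate
10 | bromomagnesium alkoxide of the C9-bromomagnesio alkene (Mg on C9 cis to C7) | CC1=CCCC(C)(C)[C@H]1CC/C(C)=C(\[Mg]Br)CCO[Mg]Br | intermediate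
11 | (3Z)-3-iodo-4-methyl-6-[(1R)-2,6,6-trimethylcyclohex-2-en-1-yl]hex-3-en-1-ol | CC1=CCCC(C)(C)[C@H]1CC/C(C)=C(\I)CCO | intermediate
12 | tert-butyl{[(3Z)-3-iodo-4-methyl-6-[(1R)-2,6,6-trimethylcyclohex-2-en-1-yl]hex-3-en-1-yl]oxy}dimethylsilane | CC1=CCCC(C)(C)[C@H]1CC/C(C)=C(\I)CCO[Si](C)(C)C(C)(C)C | intermediate
13 | tert-butyl(dimethyl){2-[(4aR,8aS)-2,5,5,8a-tetramethyl-3,4,4a,5,6,8a-hexahydronaphthalen-1-yl]ethoxy}silane | CC1=C(CCO[Si](C)(C)C(C)(C)C)[C@@]2(C)C=CCC(C)(C)[C@H]2CC1 | intermediate
14 | tert-butyl(dimethyl){2-[(4aR,8aS)-2,5,5,8a-tetramethyl-3,4,4a,5,6,7,8,8a-octahydronaphthalen-1-yl]ethoxy}silane | CC1=C(CCO[Si](C)(C)C(C)(C)C)[C@@]2(C)CCCC(C)(C)[C@H]2CC1 | intermediate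
15 | 2-[(4aR,8aS)-2,5,5,8a-tetramethyl-3,4,4a,5,6,7,8,8a-octahydronaphthalen-1-yl]ethan-1-ol | CC1=C(CCO)[C@@]2(C)CCCC(C)(C)[C@H]2CC1 | intermediate
16 | (4aR,8aS)-1-(2-bromoethyl)-2,5,5,8a-tetramethyl-3,4,4a,5,6,7,8,8a-octahydronaphthalene | CC1=C(CCBr)[C@@]2(C)CCCC(C)(C)[C@H]2CC1 | intermediate
17 | (E)-(2-bromoethenyl)trimethylsilane | C[Si](C)(C)/C=C/Br | starting material
18 | prop-2-yn-1-ol | C#CCO | starting material
19 | (4E)-5-(trimethylsilyl)pent-4-en-2-yn-1-ol | C[Si](C)(C)/C=C/C#CCO | intermediate
20 | {2-[(4aR,8aS)-2,5,5,8a-tetramethyl-3,4,4a,5,6,7,8,8a-octahydronaphthalen-1-yl]ethyl}magnesium bromide | CC1=C(CC[Mg]Br)[C@@]2(C)CCCC(C)(C)[C@H]2CC1 | intermediate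
21 | bromomagnesium alkoxide of the C14-bromomagnesio diene (Mg on C14 cis to CH2O, C12 cis to C15) | CC1=C(CC/C(CO[Mg]Br)=C(/[Mg]Br)\C=C\[Si](C)(C)C)[C@@]2(C)CCCC(C)(C)[C@H]2CC1 | intermediate
22 | (2E,4E)-2-{2-[(4aR,8aS)-2,5,5,8a-tetramethyl-3,4,4a,5,6,7,8,8a-octahydronaphthalen-1-yl]ethyl}-5-(trimethylsilyl)penta-2,4-dien-1-ol | CC1=C(CC/C(=C\C=C\[Si](C)(C)C)CO)[C@@]2(C)CCCC(C)(C)[C@H]2CC1 | intermediate
23 | (2E,4E)-5-iodo-2-{2-[(4aR,8aS)-2,5,5,8a-tetramethyl-3,4,4a,5,6,7,8,8a-octahydronaphthalen-1-yl]ethyl}penta-2,4-dien-1-ol | CC1=C(CC/C(=C\C=C\I)CO)[C@@]2(C)CCCC(C)(C)[C@H]2CC1 | intermediate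
24 | 4-bromofuran-2(5H)-one | BrC1=CC(=O)OC1 | starting material
25 | 4-(tributylstannyl)furan-2(5H)-one | CCCC[Sn](CCCC)(CCCC)C1=CC(=O)OC1 | intermediate
26 | 4-[(1E,3E)-4-(hydroxymethyl)-6-[(4aR,8aS)-2,5,5,8a-tetramethyl-3,4,4a,5,6,7,8,8a-octahydronaphthalen-1-yl]hexa-1,3-dien-1-yl]furan-2(5H)-one | CC1=C(CC/C(=C\C=C\C2=CC(=O)OC2)CO)[C@@]2(C)CCCC(C)(C)[C@H]2CC1 | target

## Step count and least certain steps

Total: 15 steps. Longest linear sequence: 13 steps (steps 1–10, 12, 13, 15). Steps 11 and 14 are single-step branches.

**Step 7 (key step).** Migratory insertion at the fully substituted C10, next to C5 and the C4 gem-dimethyl group, may be slow. The tetrasubstituted alkenylpalladium could then be reduced at C9 or decompose before ring closure, and 7-endo insertion at C1 becomes a possible leak.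

The fallback replaces the alkene insertion by an enolate coupling that forms the same C9–C10 bond. It sets out from 12.
- Hydroboration of the ring-A alkene (BH3·THF; then H2O2, NaOH) should give (3S)-3-[(3Z)-6-{[tert-butyl(dimethyl)silyl]oxy}-4-iodo-3-methylhex-3-en-1-yl]-2,4,4-trimethylcyclohexan-1-ol F1 as a mixture at C1 and C10. The hindered iodoalkene should be left alone.
- Oxidation with Dess–Martin periodinane gives the ketone (3S)-3-[(3Z)-6-{[tert-butyl(dimethyl)silyl]oxy}-4-iodo-3-methylhex-3-en-1-yl]-2,4,4-trimethylcyclohexan-1-one F2.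
- Palladium-catalysed intramolecular α-alkenylation of the ketone enolate (Pd2(dba)3, P(t-Bu)3, NaOt-Bu, THF, 60 °C) closes ring B at C10 and gives (4aR,8aS)-8-(2-{[tert-butyl(dimethyl)silyl]oxy}ethyl)-4,4,7,8a-tetramethyl-3,4,4a,5,6,8a-hexahydronaphthalen-1(2H)-one F3. The tether from C5 again enforces cis fusion, and the stereochemistry at C10 of F2 is erased in the enolate.
- Wolff–Kishner reduction (N2H4·H2O, KOH, diethylene glycol, 200 °C) removes the C1 carbonyl. The hot alkali is expected to cleave the silyl ether as well, so the route is rejoined at 15.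

**Step 5.** β-Hydride elimination from the alkyliron species would turn carbometalation into hydrometalation of 8 and waste 9. The reaction class is best known for Grignard reagents without β-hydrogens and with the Grignard reagent in excess; a bidentate phosphine such as 1,2-bis(diphenylphosphino)ethane would be tried first.

The fallback replaces iron by a stoichiometric copper reagent and an activated alkyne. It sets out from 7 through its Grignard reagent 9.
- The organocopper reagent from 9 and CuBr·SMe2 adds syn to ethyl but-2-ynoate at −78 °C, and the alkenylcopper is trapped with I2 to give ethyl (2Z)-2-iodo-3-methyl-5-[(1R)-2,6,6-trimethylcyclohex-2-en-1-yl]pent-2-enoate F4.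
- Reduction with i-Bu2AlH gives (2Z)-2-iodo-3-methyl-5-[(1R)-2,6,6-trimethylcyclohex-2-en-1-yl]pent-2-en-1-ol F5.
- MnO2 oxidation gives (2Z)-2-iodo-3-methyl-5-[(1R)-2,6,6-trimethylcyclohex-2-en-1-yl]pent-2-enal F6.
- Wittig methylenation (Ph3P=CH2) gives (6R)-6-[(3Z)-4-iodo-3-methylhexa-3,5-dien-1-yl]-1,5,5-trimethylcyclohex-1-ene F7.
- Hydroboration of the terminal vinyl group with 9-BBN and oxidation rejoins the route at 11.

**Step 12.** The reaction is normally run with the Grignard reagent in excess; here 20 is the limiting partner. Incomplete addition, addition across the conjugated enyne in another sense, or loss of anti selectivity at C13=C14 are the likely failures.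

The fallback builds C13=C14 by olefination. It sets out from 16.
- Alkylation of the sodium salt of triethyl phosphonoacetate with 16 (NaH, DMF) gives ethyl 2-(diethoxyphosphoryl)-4-[(4aR,8aS)-2,5,5,8a-tetramethyl-3,4,4a,5,6,7,8,8a-octahydronaphthalen-1-yl]butanoate F8.
- Horner–Wadsworth–Emmons reaction of F8 with the known aldehyde (2E)-3-(trimethylsilyl)prop-2-enal F9 (NaH, THF) gives mainly ethyl (2E,4E)-2-{2-[(4aR,8aS)-2,5,5,8a-tetramethyl-3,4,4a,5,6,7,8,8a-octahydronaphthalen-1-yl]ethyl}-5-(trimethylsilyl)penta-2,4-dienoate F10, the isomer with the ester trans to C15.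
- Reduction with i-Bu2AlH rejoins the route at 22.

**Step 13.** The iodinating agent may attack the electron-rich C8=C9 alkene. The C13=C14 geometry may also scramble through the allyl cation formed on ipso attack.

The fallback avoids electrophilic halogen altogether. It sets out from 16 (through 20) and from 18.
- Sonogashira coupling of 18 with (E)-1,2-dichloroethene gives (4E)-5-chloropent-4-en-2-yn-1-ol F11.
- Addition of 20 to F11 under the conditions of step 12 gives (2E,4E)-5-chloro-2-{2-[(4aR,8aS)-2,5,5,8a-tetramethyl-3,4,4a,5,6,7,8,8a-octahydronaphthalen-1-yl]ethyl}penta-2,4-dien-1-ol F12.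
- Stille coupling of the alkenyl chloride F12 with 25 under a bulky electron-rich phosphine (Pd2(dba)3, P(t-Bu)3, CsF, dioxane) gives 26 directly.

## Further compounds

F1 | step 7 | (3S)-3-[(3Z)-6-{[tert-butyl(dimethyl)silyl]oxy}-4-iodo-3-methylhex-3-en-1-yl]-2,4,4-trimethylcyclohexan-1-ol (mixture at C1 and C10) | CC1C(O)CCC(C)(C)[C@H]1CC/C(C)=C(\I)CCO[Si](C)(C)C(C)(C)C
F2 | step 7 | (3S)-3-[(3Z)-6-{[tert-butyl(dimethyl)silyl]oxy}-4-iodo-3-methylhex-3-en-1-yl]-2,4,4-trimethylcyclohexan-1-one (mixture at C10) | CC1C(=O)CCC(C)(C)[C@H]1CC/C(C)=C(\I)CCO[Si](C)(C)C(C)(C)C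
F3 | step 7 | (4aR,8aS)-8-(2-{[tert-butyl(dimethyl)silyl]oxy}ethyl)-4,4,7,8a-tetramethyl-3,4,4a,5,6,8a-hexahydronaphthalen-1(2H)-one | CC1=C(CCO[Si](C)(C)C(C)(C)C)[C@@]2(C)C(=O)CCC(C)(C)[C@H]2CC1
F4 | step 5 | ethyl (2Z)-2-iodo-3-methyl-5-[(1R)-2,6,6-trimethylcyclohex-2-en-1-yl]pent-2-enoate | CC1=CCCC(C)(C)[C@H]1CC/C(C)=C(\I)C(=O)OCC
F5 | step 5 | (2Z)-2-iodo-3-methyl-5-[(1R)-2,6,6-trimethylcyclohex-2-en-1-yl]pent-2-en-1-ol | CC1=CCCC(C)(C)[C@H]1CC/C(C)=C(\I)CO
F6 | step 5 | (2Z)-2-iodo-3-methyl-5-[(1R)-2,6,6-trimethylcyclohex-2-en-1-yl]pent-2-enal | CC1=CCCC(C)(C)[C@H]1CC/C(C)=C(\I)C=O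
F7 | step 5 | (6R)-6-[(3Z)-4-iodo-3-methylhexa-3,5-dien-1-yl]-1,5,5-trimethylcyclohex-1-ene | CC1=CCCC(C)(C)[C@H]1CC/C(C)=C(\I)C=C
F8 | step 12 | ethyl 2-(diethoxyphosphoryl)-4-[(4aR,8aS)-2,5,5,8a-tetramethyl-3,4,4a,5,6,7,8,8a-octahydronaphthalen-1-yl]butanoate | CC1=C(CCC(C(=O)OCC)P(=O)(OCC)OCC)[C@@]2(C)CCCC(C)(C)[C@H]2CC1
F9 | step 12 | (2E)-3-(trimethylsilyl)prop-2-enal | C[Si](C)(C)/C=C/C=O
F10 | step 12 | ethyl (2E,4E)-2-{2-[(4aR,8aS)-2,5,5,8a-tetramethyl-3,4,4a,5,6,7,8,8a-octahydronaphthalen-1-yl]ethyl}-5-(trimethylsilyl)penta-2,4-dienoate | CC1=C(CC/C(=C\C=C\[Si](C)(C)C)C(=O)OCC)[C@@]2(C)CCCC(C)(C)[C@H]2CC1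
F11 | step 13 | (4E)-5-chloropent-4-en-2-yn-1-ol | Cl/C=C/C#CCO
F12 | step 13 | (2E,4E)-5-chloro-2-{2-[(4aR,8aS)-2,5,5,8a-tetramethyl-3,4,4a,5,6,7,8,8a-octahydronaphthalen-1-yl]ethyl}penta-2,4-dien-1-ol | CC1=C(CC/C(=C\C=C\Cl)CO)[C@@]2(C)CCCC(C)(C)[C@H]2CC1
A1 | alternative 1 | 4-[(3E)-4-({[tert-butyl(dimethyl)silyl]oxy}methyl)-6-[(4aR,8aS)-2,5,5,8a-tetramethyl-3,4,4a,5,6,7,8,8a-octahydronaphthalen-1-yl]hex-3-en-1-yn-1-yl]furan-2(5H)-one | CC1=C(CC/C(=C\C#CC2=CC(=O)OC2)CO[Si](C)(C)C(C)(C)C)[C@@]2(C)CCCC(C)(C)[C@H]2CC1
A2 | alternative 1 | tert-butyl(dimethyl){[(2E)-2-{2-[(4aR,8aS)-2,5,5,8a-tetramethyl-3,4,4a,5,6,7,8,8a-octahydronaphthalen-1-yl]ethyl}pent-2-en-4-yn-1-yl]oxy}silane | CC1=C(CC/C(=C\C#C)CO[Si](C)(C)C(C)(C)C)[C@@]2(C)CCCC(C)(C)[C@H]2CC1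
A3 | alternative 1 | ethyl 4-hydroxybut-2-ynoate | CCOC(=O)C#CCO
A4 | alternative 2 | cis-fused 4-(2-{[tert-butyl(dimethyl)silyl]oxy}ethyl)-3,4a,8,8-tetramethyl-1,2,4a,5,6,7,8,8a-octahydronaphthalene-1-carbaldehyde (formyl group on C6) | CC1=C(CCO[Si](C)(C)C(C)(C)C)[C@@]2(C)CCCC(C)(C)[C@H]2[C@H](C=O)C1
A5 | alternative 2 | (2E,8Z)-9-(2-{[tert-butyl(dimethyl)silyl]oxy}ethyl)-4,4,8,10-tetramethylundeca-2,8,10-trienal | O=C/C=C/C(C)(C)CCC/C(C)=C(/CCO[Si](C)(C)C(C)(C)C)C(C)=C
A6 | alternative 3 | 2-(4-{[tert-butyl(dimethyl)silyl]oxy}but-1-en-2-yl)-2,6,6-trimethylcyclohex-3-ene-1-carboxylic acid (carboxyl cis to the butenyl group) | OC(=O)[C@@H]1C(C)(C)CC=C[C@]1(C)C(=C)CCO[Si](C)(C)C(C)(C)C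
A7 | alternative 3 | (6S)-6-[(1E)-5-{[tert-butyl(dimethyl)silyl]oxy}-2-methyl-3-methylidenepent-1-en-1-yl]-4,4-dimethyloxan-2-one | O=C1CC(C)(C)C[C@H](O1)/C=C(\C)C(=C)CCO[Si](C)(C)C(C)(C)C
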